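Everything rests on opening ring C at the aryl ether bond C8a–O1. In the flavanone, O1 ties aromatic C8a of ring A to the sole stereocentre, benzylic C2. An alcohol whose (S) configuration is already settled can therefore be joined to C8a while its own C2–O bond stays untouched. One palladium-catalysed intramolecular O-arylation thus closes the pyran ring and hands the stereocentre on with retention. The precursor is an open 1,3-diarylpropane. It has a ring A bromide (Br on C8a) carrying the 5,7-dimethoxy and 6-prenyl groups, the future C4 parked as a silyl ether, and a free (S)-carbinol beside the trimethoxyphenyl ring B, set by catalytic asymmetric ketone reduction.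

Key step: step 7

Remarks on the chemistry
- Assumption: the aldol centre (future C4) is carried as both epimers from step 4 to step 8 and is erased in step 9. Its atom is therefore left undefined in the SMILES.
- Ring A is built on 1-bromo-3,5-difluorobenzene, not on the dimethoxy analogue. On 1-bromo-3,5-dimethoxybenzene an alkyllithium would exchange the bromine, and a lithium amide would take the proton beside bromine and open an aryne channel.
- Fluorine makes both metalations regiochemically unambiguous and keeps every step after prenylation non-acidic. It is exchanged for methoxy once the formyl group activates it.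
- Catecholborane, not BH3, serves as hydride source in the asymmetric reduction, because BH3 would hydroborate the prenyl alkene.
- The TBS group at C4–O is kept. It is large enough to slow O-to-O migration under carbonate and small enough not to shield C8a–Br.

Step 1
Reactants: 1 1-bromo-3,5-difluorobenzene; 2 prenyl bromide (1-bromo-3-methylbut-2-ene)
Product: 4 5-bromo-1,3-difluoro-2-(3-methylbut-2-en-1-yl)benzene, via aryllithium 3 (not isolated)
Conditions: LiN(i-Pr)2 (1.05 equiv), THF, −78 °C; then 2 (1.2 equiv), −78 to −20 °C
Reagents that add atoms: none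
Why: Directed ortho-lithiation followed by SN2 allylation: the proton between the two fluorines is by far the most acidic on the ring, the amide base leaves the C–Br bond alone, and aryllithium 3, stable at −78 °C, should attack the unhindered primary carbon of 2 because the tertiary terminus is closed to a 2,6-disubstituted aryl nucleophile.

Step 2
Reactants: 4 5-bromo-1,3-difluoro-2-(3-methylbut-2-en-1-yl)benzene
Product: 7 6-bromo-2,4-difluoro-3-(3-methylbut-2-en-1-yl)benzaldehyde, via aryllithium 5 (not isolated), via lithium hemiaminolate 6 (not isolated)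
Conditions: LiN(i-Pr)2 (1.1 equiv), THF, −78 °C; DMF (2 equiv), −78 °C; AcOH quench, then H2O
Reagents that add atoms: N,N-dimethylformamide, CN(C)C=O
Why: Second directed ortho-lithiation and DMF formylation: the two remaining ring protons are equivalent and each is acidified by a flanking fluorine and bromine, so ring deprotonation should outrun removal of an allylic–benzylic proton, while −78 °C and a short ageing time hold back aryne formation from 5 before DMF traps it as 6, which collapses to the aldehyde on quench.

Step 3
Reactants: 7 6-bromo-2,4-difluoro-3-(3-methylbut-2-en-1-yl)benzaldehyde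
Product: 9 6-bromo-2,4-dimethoxy-3-(3-methylbut-2-en-1-yl)benzaldehyde, via monofluoride 8 (not isolated)
Conditions: NaOMe (3 equiv), MeOH–THF, 65 °C
Reagents that add atoms: sodium methoxide, C[O-].[Na+]
Why: Twofold nucleophilic aromatic substitution (addition–elimination): both fluorides stand ortho or para to the formyl acceptor (the para one probably leaves first, giving 8) and fluoride departs far faster than bromide in such reactions, so C6–Br should survive, the order of the two exchanges is irrelevant because the same nucleophile enters twice, and the basic medium leaves the prenyl group untouched.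

Step 4
Reactants: 9 6-bromo-2,4-dimethoxy-3-(3-methylbut-2-en-1-yl)benzaldehyde; 10 3',4',5'-trimethoxyacetophenone
Product: 13 rac-3-[6-bromo-2,4-dimethoxy-3-(3-methylbut-2-en-1-yl)phenyl]-3-hydroxy-1-(3,4,5-trimethoxyphenyl)propan-1-one, via lithium enolate 11 (not isolated), via lithium aldolate 12 (not isolated)
Conditions: 10, LiN(i-Pr)2 (1.05 equiv), THF, −78 °C; then 9, −78 °C; AcOH in THF at −78 °C
Reagents that add atoms: none
Why: Kinetic lithium enolate aldol addition to a non-enolisable aldehyde: preformed 11 adds at −78 °C, lithium chelation by the ortho methoxy group steadies aldolate 12, and the cold acidic quench forestalls retro-aldol cleavage and dehydration, while the new carbinol centre is racemic, which is harmless because step 9 erases it.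

Step 5
Reactants: 13 rac-β-hydroxy ketone
Product: 14 rac-3-[6-bromo-2,4-dimethoxy-3-(3-methylbut-2-en-1-yl)phenyl]-3-[(tert-butyldimethylsilyl)oxy]-1-(3,4,5-trimethoxyphenyl)propan-1-one
Conditions: TBSOTf (1.3 equiv), 2,6-lutidine (2 equiv), CH2Cl2, −78 to 0 °C
Reagents that add atoms: tert-butyldimethylsilyl triflate, CC(C)(C)[Si](C)(C)OS(=O)(=O)C(F)(F)F
Why: Silyl triflate silylation under a hindered pyridine base: the reagent is reactive enough for the crowded benzylic alcohol at low temperature, and 2,6-lutidine is too weak and too hindered to start β-elimination to the chalcone or to enolise the ketone.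

Step 6
Reactants: 14 rac-β-silyloxy ketone
Product: 16 (1S)-3-[6-bromo-2,4-dimethoxy-3-(3-methylbut-2-en-1-yl)phenyl]-3-[(tert-butyldimethylsilyl)oxy]-1-(3,4,5-trimethoxyphenyl)propan-1-ol as both C3 epimers, via borate ester 15 (not isolated)
Conditions: (R)-Me-CBS oxazaborolidine (15 mol %), catecholborane (1.8 equiv), toluene, −78 to −40 °C; then H2O, aq. NaOH wash
Reagents that add atoms: none
Why: Corey–Bakshi–Shibata reduction: the ketone binds to the ring boron of the (R)-oxazaborolidine with the aryl group as the large flank pointing away, hydride reaches the Re face and gives the 1S carbinol in both C3 series under catalyst control, and catecholborane is chosen because, unlike BH3, it does not hydroborate the prenyl alkene at these temperatures.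

Step 7
Reactants: 16 (1S)-bromo carbinol, both C3 epimers
Product: 17 (2S)-4-[(tert-butyldimethylsilyl)oxy]-5,7-dimethoxy-6-(3-methylbut-2-en-1-yl)-2-(3,4,5-trimethoxyphenyl)chroman as both C4 epimers
Conditions: Pd(OAc)2 (5 mol %), rac-2-(di-tert-butylphosphino)-1,1'-binaphthyl (6 mol %), Cs2CO3 (1.5 equiv), toluene, 80 °C
Reagents that add atoms: none
Why: Zerovalent palladium, formed from Pd(OAc)2 and the bulky biaryl di-tert-butylphosphine, inserts into C8a–Br, the C2 hydroxyl binds to divalent palladium and is deprotonated by carbonate, and C(aryl)–O reductive elimination releases 17 (intramolecular Buchwald–Hartwig etherification, the established way from 3-(2-bromoaryl)propan-1-ols to chromans). Ring C closes by contraction of a seven-membered oxapalladacycle (Pd, C8a, C4a, C4, C3, C2, O1) to the six-membered pyran, formally a 6-exo attack of O1 on C8a. No stereocentre is created: the C2–O bond is never broken, so 2S follows from 1S with retention, and both C4 epimers are carried on. The selectivity needed is reductive elimination over β-hydride elimination of the benzylic alkoxide, which the large monophosphine (crowded palladium without a free cis site) and the intramolecular setting should secure. The substrate helps further: C8a is meta to both methoxy groups and so is not deactivated toward oxidative addition, the silyl ether at C4 rules out retro-aldol cleavage and chalcone formation, and the prenyl group sits para to C8a, out of reach of a Heck closure. Insoluble carbonate in toluene keeps free alkoxide scarce, which should hold back O-to-O silyl migration.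

Step 8
Reactants: 17 (2S)-4-O-TBS flavan
Product: 18 (2S)-5,7-dimethoxy-6-(3-methylbut-2-en-1-yl)-2-(3,4,5-trimethoxyphenyl)chroman-4-ol as both C4 epimers
Conditions: Bu4NF (1.5 equiv), THF, 0 °C to rt; neutral aqueous work-up
Reagents that add atoms: none
Why: Fluoride-mediated desilylation driven by Si–F bond formation: at this oxidation level the molecule has no base-sensitive function, C2 is not involved, and acidic reagents, which would ionise the electron-rich benzylic C4–O bond, are avoided.

Step 9
Reactants: 18 (2S)-flavan-4-ol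
Product: 19 (2S)-5,7-dimethoxy-6-(3-methylbut-2-en-1-yl)-2-(3,4,5-trimethoxyphenyl)chroman-4-one
Conditions: Dess–Martin periodinane (1.3 equiv), NaHCO3 (5 equiv), CH2Cl2, 0 °C to rt
Reagents that add atoms: none
Why: Dess–Martin oxidation: the buffered, base-free conditions convert both C4 epimers into one ketone, spare the prenyl alkene and the electron-rich rings, and offer no base for retro-oxa-Michael opening of ring C, so 2S should persist.

Step 10
Reactants: 19 (2S)-5-O-methyl flavanone
Product: 21 artoflavanone, (2S)-5-hydroxy-7-methoxy-6-(3-methylbut-2-en-1-yl)-2-(3,4,5-trimethoxyphenyl)chroman-4-one, via magnesium phenolate 20 (not isolated)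
Conditions: MgI2·OEt2 (2 equiv), THF, 50 °C; then cold 0.1 M HCl
Reagents that add atoms: none
Why: Chelation-controlled aryl methyl ether cleavage: magnesium binds the C4 carbonyl and the peri O5 in a six-membered chelate, so iodide removes only that methyl group by SN2 while the 7-, 3'-, 4'- and 5'-methoxy groups lack such activation, and the aprotic, base-free medium (a reagent known to spare the prenyl group of 5-methoxy prenylflavanones) should neither protonate the alkene nor open ring C, so 2S is kept.

Compound list
1 | 1-bromo-3,5-difluorobenzene | Fc1cc(F)cc(Br)c1 | starting material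
2 | prenyl bromide (1-bromo-3-methylbut-2-ene) | CC(C)=CCBr | starting material
3 | (4-bromo-2,6-difluorophenyl)lithium | [Li]c1c(F)cc(Br)cc1F | intermediate
4 | 5-bromo-1,3-difluoro-2-(3-methylbut-2-en-1-yl)benzene | CC(C)=CCc1c(F)cc(Br)cc1F | intermediate
5 | [6-bromo-2,4-difluoro-3-(3-methylbut-2-en-1-yl)phenyl]lithium | [Li]c1c(Br)cc(F)c(CC=C(C)C)c1F | intermediate
6 | lithium [6-bromo-2,4-difluoro-3-(3-methylbut-2-en-1-yl)phenyl](dimethylamino)methanolate | CN(C)C(O[Li])c1c(Br)cc(F)c(CC=C(C)C)c1F | intermediate
7 | 6-bromo-2,4-difluoro-3-(3-methylbut-2-en-1-yl)benzaldehyde | O=Cc1c(Br)cc(F)c(CC=C(C)C)c1F | intermediate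
8 | 6-bromo-2-fluoro-4-methoxy-3-(3-methylbut-2-en-1-yl)benzaldehyde | O=Cc1c(Br)cc(OC)c(CC=C(C)C)c1F | intermediate
9 | 6-bromo-2,4-dimethoxy-3-(3-methylbut-2-en-1-yl)benzaldehyde | O=Cc1c(Br)cc(OC)c(CC=C(C)C)c1OC | intermediate
10 | 3',4',5'-trimethoxyacetophenone | CC(=O)c1cc(OC)c(OC)c(OC)c1 | starting material
11 | lithium enolate of 10 | [Li]OC(=C)c1cc(OC)c(OC)c(OC)c1 | intermediate
12 | lithium aldolate of 13 (racemic) | COc1cc(Br)c(c(OC)c1CC=C(C)C)C(O[Li])CC(=O)c1cc(OC)c(OC)c(OC)c1 | intermediate
13 | rac-3-[6-bromo-2,4-dimethoxy-3-(3-methylbut-2-en-1-yl)phenyl]-3-hydroxy-1-(3,4,5-trimethoxyphenyl)propan-1-one | COc1cc(Br)c(c(OC)c1CC=C(C)C)C(O)CC(=O)c1cc(OC)c(OC)c(OC)c1 | intermediate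
14 | rac-3-[6-bromo-2,4-dimethoxy-3-(3-methylbut-2-en-1-yl)phenyl]-3-[(tert-butyldimethylsilyl)oxy]-1-(3,4,5-trimethoxyphenyl)propan-1-one | COc1cc(Br)c(c(OC)c1CC=C(C)C)C(O[Si](C)(C)C(C)(C)C)CC(=O)c1cc(OC)c(OC)c(OC)c1 | intermediate
15 | 1,3,2-benzodioxaborol-2-yl (catechol borate) ester of 16, 1S, both C3 epimers | COc1cc(Br)c(c(OC)c1CC=C(C)C)C(O[Si](C)(C)C(C)(C)C)C[C@@H](c1cc(OC)c(OC)c(OC)c1)OB1Oc2ccccc2O1 | intermediate
16 | (1S)-3-[6-bromo-2,4-dimethoxy-3-(3-methylbut-2-en-1-yl)phenyl]-3-[(tert-butyldimethylsilyl)oxy]-1-(3,4,5-trimethoxyphenyl)propan-1-ol, both C3 epimers | COc1cc(Br)c(c(OC)c1CC=C(C)C)C(O[Si](C)(C)C(C)(C)C)C[C@@H](c1cc(OC)c(OC)c(OC)c1)O | intermediate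
17 | (2S)-4-[(tert-butyldimethylsilyl)oxy]-5,7-dimethoxy-6-(3-methylbut-2-en-1-yl)-2-(3,4,5-trimethoxyphenyl)chroman, both C4 epimers | COc1cc2c(c(OC)c1CC=C(C)C)C(O[Si](C)(C)C(C)(C)C)C[C@@H](c1cc(OC)c(OC)c(OC)c1)O2 | intermediate
18 | (2S)-5,7-dimethoxy-6-(3-methylbut-2-en-1-yl)-2-(3,4,5-trimethoxyphenyl)chroman-4-ol, both C4 epimers | COc1cc2c(c(OC)c1CC=C(C)C)C(O)C[C@@H](c1cc(OC)c(OC)c(OC)c1)O2 | intermediate
19 | (2S)-5,7-dimethoxy-6-(3-methylbut-2-en-1-yl)-2-(3,4,5-trimethoxyphenyl)chroman-4-one | COc1cc2c(c(OC)c1CC=C(C)C)C(=O)C[C@@H](c1cc(OC)c(OC)c(OC)c1)O2 | intermediate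
20 | iodomagnesium 5-phenolate of 21 (chelated to the C4 carbonyl), 2S | COc1cc2c(c(O[Mg]I)c1CC=C(C)C)C(=O)C[C@@H](c1cc(OC)c(OC)c(OC)c1)O2 | intermediate
21 | artoflavanone, (2S)-5-hydroxy-7-methoxy-6-(3-methylbut-2-en-1-yl)-2-(3,4,5-trimethoxyphenyl)chroman-4-one | COc1cc2c(c(O)c1CC=C(C)C)C(=O)C[C@@H](c1cc(OC)c(OC)c(OC)c1)O2 | target

Total step count: 10. Longest linear sequence: 10 steps, from 1.

Steps most likely to fail

**Step 7.** Three processes may go wrong:
- β-hydride elimination at the palladium alkoxide, with loss of bromine and reoxidation of the carbinol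
- slow oxidative addition next to the crowded silyloxy-bearing carbon
- silyl migration to the C2 oxygen

The fallback closes ring C at the other ether bond, C2–O1, by an intramolecular Mitsunobu etherification with inversion. It sets out from 14 and comes back at 17. Ketone 14 is reduced as in step 6 but with the (S)-oxazaborolidine, giving the (1R)-bromo carbinol F1. Miyaura borylation (PdCl2(dppf), B2pin2, KOAc, dioxane, 80 °C; this ligand and weak base do not promote etherification) gives the pinacol boronate F2. NaBO3·4H2O in THF–H2O gives the phenol F3. PPh3 and DIAD in toluene at 0 °C then displace the activated carbinol oxygen by the phenol, turning 1R into 2S and delivering 17.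

**Step 10.** Three processes may go wrong:
- erosion of optical purity through reversible opening of ring C at the chelated ketone
- proton-induced cyclisation of the freed 5-hydroxyl onto the prenyl group during work-up
- cleavage of a further methyl ether on ring B

The fallback moves the chelation-controlled demethylation to an achiral stage and carries O5 under a group that leaves under mild acid. It sets out from 9 and comes back at 21. MgI2·OEt2 cleaves the methoxy group beside the formyl group of 9 to give 6-bromo-2-hydroxy-4-methoxy-3-prenylbenzaldehyde F4. MOMCl and i-Pr2NEt give the methoxymethyl ether F5. The operations of steps 4 to 9 are then repeated unchanged, through: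
- the racemic aldol F6
- the silyl ether ketone F7
- the (1S)-carbinol F8
- the (2S)-flavan silyl ether F9
- the (2S)-flavan-4-ol F10
- the (2S)-5-O-MOM flavanone F11

The peri acetal of F11 is finally removed with dilute HCl in MeOH at or below 40 °C to give 21.

**Step 6.** Three processes may go wrong:
- poor facial selectivity, because the small flank of the ketone is β-branched
- unequal behaviour of the two enantiomers of racemic 14 toward one catalyst enantiomer
- slow turnover of the electron-rich aryl ketone

The fallback abandons Lewis-acid-organised borane delivery for outer-sphere metal–ligand bifunctional hydrogen transfer. This mode recognises the aryl ring by an attractive CH–π contact rather than by size. It is a Noyori–Ikariya asymmetric transfer hydrogenation with RuCl[(S,S)-TsDPEN](p-cymene) and HCO2H–Et3N in CH2Cl2 at 25–30 °C, which also leaves the alkene alone. It sets out from 14 and comes back at 16, and it makes no compound outside the list (entry F0).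

Further compounds
F1 | step 7 | (1R)-3-[6-bromo-2,4-dimethoxy-3-(3-methylbut-2-en-1-yl)phenyl]-3-[(tert-butyldimethylsilyl)oxy]-1-(3,4,5-trimethoxyphenyl)propan-1-ol, both C3 epimers | COc1cc(Br)c(c(OC)c1CC=C(C)C)C(O[Si](C)(C)C(C)(C)C)C[C@H](c1cc(OC)c(OC)c(OC)c1)O
F2 | step 7 | pinacol boronate of F1 (Bpin in place of Br), 1R | COc1cc(B2OC(C)(C)C(C)(C)O2)c(c(OC)c1CC=C(C)C)C(O[Si](C)(C)C(C)(C)C)C[C@H](c1cc(OC)c(OC)c(OC)c1)O
F3 | step 7 | phenol from F2 (OH in place of Bpin), 1R | COc1cc(O)c(c(OC)c1CC=C(C)C)C(O[Si](C)(C)C(C)(C)C)C[C@H](c1cc(OC)c(OC)c(OC)c1)O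
F4 | step 10 | 6-bromo-2-hydroxy-4-methoxy-3-(3-methylbut-2-en-1-yl)benzaldehyde | O=Cc1c(Br)cc(OC)c(CC=C(C)C)c1O
F5 | step 10 | 6-bromo-4-methoxy-2-(methoxymethoxy)-3-(3-methylbut-2-en-1-yl)benzaldehyde | O=Cc1c(Br)cc(OC)c(CC=C(C)C)c1OCOC
F6 | step 10 | rac-3-[6-bromo-4-methoxy-2-(methoxymethoxy)-3-(3-methylbut-2-en-1-yl)phenyl]-3-hydroxy-1-(3,4,5-trimethoxyphenyl)propan-1-one | COCOc1c(CC=C(C)C)c(OC)cc(Br)c1C(O)CC(=O)c1cc(OC)c(OC)c(OC)c1
F7 | step 10 | TBS ether of F6 (racemic) | COCOc1c(CC=C(C)C)c(OC)cc(Br)c1C(O[Si](C)(C)C(C)(C)C)CC(=O)c1cc(OC)c(OC)c(OC)c1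
F8 | step 10 | (1S)-carbinol from F7, both C3 epimers | COCOc1c(CC=C(C)C)c(OC)cc(Br)c1C(O[Si](C)(C)C(C)(C)C)C[C@@H](c1cc(OC)c(OC)c(OC)c1)O
F9 | step 10 | (2S)-4-[(tert-butyldimethylsilyl)oxy]-7-methoxy-5-(methoxymethoxy)-6-(3-methylbut-2-en-1-yl)-2-(3,4,5-trimethoxyphenyl)chroman, both C4 epimers | COCOc1c(CC=C(C)C)c(OC)cc2c1C(O[Si](C)(C)C(C)(C)C)C[C@@H](c1cc(OC)c(OC)c(OC)c1)O2
F10 | step 10 | (2S)-7-methoxy-5-(methoxymethoxy)-6-(3-methylbut-2-en-1-yl)-2-(3,4,5-trimethoxyphenyl)chroman-4-ol, both C4 epimers | COCOc1c(CC=C(C)C)c(OC)cc2c1C(O)C[C@@H](c1cc(OC)c(OC)c(OC)c1)O2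
F11 | step 10 | (2S)-7-methoxy-5-(methoxymethoxy)-6-(3-methylbut-2-en-1-yl)-2-(3,4,5-trimethoxyphenyl)chroman-4-one | COCOc1c(CC=C(C)C)c(OC)cc2c1C(=O)C[C@@H](c1cc(OC)c(OC)c(OC)c1)O2
F0 | step 6 | none | none
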